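**Plan**
- The chain is numbered C1 (benzylic) to C13, and the stereocentre C2 is (R). The ester oxygen on C2 stands 1,3 to C4, so O, C2, C3 and C4 can be tied into an oxetane ring. In that ring C4 is a strain-activated primary electrophile, and its leaving group is the oxygen the target carries acetylated.
- Retrosynthetic cuts, in order: phenol O–benzyl; C4–C5 together with O–acetyl (oxetane + nonyl Grignard reagent + Ac2O in one flask); C3–C4 and C4–O (CH2 insertion into a terminal epoxide); aryl–C1 (aryl Grignard reagent + epichlorohydrin).
- Forward order: the arene is joined to the C1–C3 unit, the epoxide is closed and expanded to the oxetane (the only ring built, and a temporary one), the C5–C13 chain opens it with acetylation in the same flask, and the benzyl group is removed.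
- Stereochemistry: C2 comes from (S)-epichlorohydrin. Its C–O bond is never broken, and only the CIP descriptor changes along the way.
- The mono-O-methylated resorcinol is bought as 3-bromo-5-methoxyphenol, so two phenols never have to be told apart.

Key step: step 4

Assumption: 3-bromo-5-methoxyphenol, (S)-epichlorohydrin and nonylmagnesium bromide (ether solution) are taken as commercial, and CIP analysis of the given SMILES gives (R) at C2.

**Step 1**
Reactants: 1 3-bromo-5-methoxyphenol
Product: 2 1-(benzyloxy)-3-bromo-5-methoxybenzene
Conditions: BnBr, K2CO3, DMF, rt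
Reagents that add atoms: benzyl bromide, BrCc1ccccc1
Why: Williamson ether synthesis on the only acidic OH; the benzyl ether should survive Grignard, ylide and cuprate chemistry and can be removed at the end under neutral conditions that spare the acetate.

**Step 2**
Reactants: 2 1-(benzyloxy)-3-bromo-5-methoxybenzene, 3 (S)-epichlorohydrin
Product: 5 (S)-1-[3-(benzyloxy)-5-methoxyphenyl]-3-chloropropan-2-ol, via aryl Grignard reagent 4 (not isolated)
Conditions: Mg, I2 (cat.), THF, reflux; then CuI (10 mol %), 3, THF, −40 → 0 °C; then H2O work-up
Reagents that add atoms: magnesium, [Mg] (held only in intermediate 4)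
Why: Copper-catalysed Grignard opening of a terminal epoxide at its unsubstituted CH2 (SN2) leaves the C–O bond of the stereocentre of 3 untouched, so the configuration passes unchanged into 5, and isolating the chlorohydrin removes any material formed by direct chloride displacement.

**Step 3**
Reactants: 5 (S)-1-[3-(benzyloxy)-5-methoxyphenyl]-3-chloropropan-2-ol
Product: 7 (S)-2-[3-(benzyloxy)-5-methoxybenzyl]oxetane, via epoxide 6 (not isolated)
Conditions: Me3S(O)I (3 equiv), KOt-Bu (4 equiv), t-BuOH, 65 °C
Reagents that add atoms: trimethylsulfoxonium iodide, C[S+](C)(C)=O.[I-]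
Why: Base closes the chlorohydrin to the terminal epoxide, dimethylsulfoxonium methylide attacks its CH2 terminus, and the γ-sulfoxonium alkoxide closes 4-exo-tet with loss of DMSO (Corey–Chaykovsky-type epoxide-to-oxetane ring expansion); the C2–O bond is never broken, so the stereocentre is retained, and further expansion to the oxolane needs much higher temperature.

**Step 4**
Reactants: 7 (S)-2-[3-(benzyloxy)-5-methoxybenzyl]oxetane, 8 nonylmagnesium bromide
Product: 10 (R)-1-[3-(benzyloxy)-5-methoxyphenyl]tridecan-2-yl acetate, via bromomagnesium alkoxide 9 (not isolated)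
Conditions: 8 (2 equiv), CuI (15 mol %), THF/Et2O, 0 → 40 °C; then Ac2O (excess), DMAP (cat.), 0 °C → rt; then H2O work-up
Reagents that add atoms: acetic anhydride, CC(=O)OC(C)=O
Why: Nonylmagnesium bromide and CuI form a magnesium nonylcuprate, Mg(II) binds the ring oxygen, and the cuprate attacks C4 from the rear of the C4–O bond (SN2-type oxidative addition, then reductive elimination from Cu(III)), so the C4–C5 bond forms as roughly 105 kJ/mol of ring strain is released and the ring oxygen leaves as the C2 alkoxide 9. The closest known reaction type is the copper-catalysed ring opening of oxetanes and epoxides by Grignard reagents, followed by routine trapping of a magnesium alkoxide with an anhydride. No ring is closed; the temporary oxetane is the only ring opened, and it leaves no helper atom behind because its oxygen becomes the ester oxygen of the target. No new stereocentre arises: the C2–O bond is not involved, so C2 keeps its configuration, and the change from (S) in 7 to (R) in 10 only reflects the changed CIP ranking of C3 against C1. The step needs attack at C4 rather than C2, which the substrate secures because C4 is primary and unbranched while C2 is secondary and shielded by the arylmethyl group, and it needs intermolecular alkyl transfer to outrun attack of the electron-rich arene carbons ortho to the side chain on C4, which is why strong Lewis acids such as BF3 are left out. Acetylation is site-selective by construction, since alkoxide 9 is the only oxygen nucleophile present while the phenol is benzylated, so chain junction, release of the carbinol oxygen and ester formation are settled in one operation.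

**Step 5**
Reactants: 10 (R)-1-[3-(benzyloxy)-5-methoxyphenyl]tridecan-2-yl acetate
Product: 11 (R)-1-(3-hydroxy-5-methoxyphenyl)tridecan-2-yl acetate
Conditions: H2 (1 atm), 10 % Pd/C, EtOAc, rt
Reagents that add atoms: none
Why: Catalytic hydrogenolysis of the aryl benzyl ether; the acetate sits on a homobenzylic rather than benzylic carbon, so its C–O bond and the stereocentre should be inert, and the neutral aprotic solvent excludes transesterification.

**Compound list**
1 | 3-bromo-5-methoxyphenol | COc1cc(O)cc(Br)c1 | starting material
2 | 1-(benzyloxy)-3-bromo-5-methoxybenzene | COc1cc(Br)cc(OCc2ccccc2)c1 | intermediate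
3 | (S)-epichlorohydrin, (S)-2-(chloromethyl)oxirane | ClC[C@@H]1CO1 | starting material
4 | [3-(benzyloxy)-5-methoxyphenyl]magnesium bromide | COc1cc([Mg]Br)cc(OCc2ccccc2)c1 | intermediate
5 | (S)-1-[3-(benzyloxy)-5-methoxyphenyl]-3-chloropropan-2-ol | ClC[C@H](Cc1cc(OCc2ccccc2)cc(OC)c1)O | intermediate
6 | (S)-2-[3-(benzyloxy)-5-methoxybenzyl]oxirane | C1[C@H](Cc2cc(OCc3ccccc3)cc(OC)c2)O1 | intermediate
7 | (S)-2-[3-(benzyloxy)-5-methoxybenzyl]oxetane | C1C[C@H](Cc2cc(OCc3ccccc3)cc(OC)c2)O1 | intermediate
8 | nonylmagnesium bromide | CCCCCCCCC[Mg]Br | starting material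
9 | bromomagnesium (R)-1-[3-(benzyloxy)-5-methoxyphenyl]tridecan-2-olate | CCCCCCCCCCC[C@H](Cc1cc(OCc2ccccc2)cc(OC)c1)O[Mg]Br | intermediate
10 | (R)-1-[3-(benzyloxy)-5-methoxyphenyl]tridecan-2-yl acetate | CCCCCCCCCCC[C@H](Cc1cc(OCc2ccccc2)cc(OC)c1)OC(C)=O | intermediate
11 | (R)-1-(3-hydroxy-5-methoxyphenyl)tridecan-2-yl acetate | CCCCCCCCCCC[C@H](Cc1cc(O)cc(OC)c1)OC(C)=O | target

Total step count: 5. Longest linear sequence: 5 steps (from 1).

**Steps most likely to fail**

**Step 4.**
- What may go wrong: carbon–carbon bond formation at the 2-substituted oxetane may be slow, so that bromide from the Schlenk equilibrium opens the ring first. Acylation of the magnesium alkoxide may also stay incomplete beside surplus Grignard reagent.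
- Fallback (sets out from 7, comes back at 10): the order of events is inverted and the organomagnesium nucleophile is given up.
- Oxetane 7 is opened acylatively with acetyl bromide (CH2Cl2, 0 °C). O-acylation gives an acyloxonium ion that bromide opens at the primary C4. This should give (S)-4-bromo-1-[3-(benzyloxy)-5-methoxyphenyl]butan-2-yl acetate F1, with the acetate already in place.
- 1-Nonene is hydroborated with 9-BBN-H to B-nonyl-9-borabicyclo[3.3.1]nonane F2.
- F1 and F2 are joined by an alkyl–alkyl Suzuki–Miyaura coupling (Pd(OAc)2, PCy3, K3PO4·H2O, THF, rt). It forms the same C4–C5 bond, tolerates the ester and delivers 10.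

**Step 3.**
- What may go wrong: the base may isomerise the benzyl-substituted epoxide to the conjugated allylic alcohol, or the 4-exo-tet closure may be slow.
- Fallback (sets out from 5, comes back at 11): no four-membered ring is made, and the chain is joined by metathesis.
- Chlorohydrin 5 is closed with NaOH (Et2O/H2O) to epoxide 6, which is now isolated.
- Vinylmagnesium bromide/CuI opens 6 to (R)-1-[3-(benzyloxy)-5-methoxyphenyl]pent-4-en-2-ol F3.
- Ac2O/pyridine/DMAP gives (R)-1-[3-(benzyloxy)-5-methoxyphenyl]pent-4-en-2-yl acetate F4.
- Cross metathesis of F4 with excess 1-decene (second-generation ruthenium carbene catalyst, CH2Cl2, 40 °C) builds C4=C5. The product is (R,E)-1-[3-(benzyloxy)-5-methoxyphenyl]tridec-4-en-2-yl acetate F5, whose alkene geometry is of no consequence.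
- H2, Pd/C in EtOAc then saturates the alkene and cleaves the benzyl ether in one operation to give 11.

**Step 2.**
- What may go wrong: formation of the aryl Grignard reagent may be sluggish or burdened by homocoupling. Halide may also interchange the two termini of epichlorohydrin, which would erode the enantiopurity.
- Fallback (sets out from 2, comes back at 6): the stereocentre is taken from a catalyst instead of the chiral pool, and no arylmagnesium species is used.
- Suzuki–Miyaura allylation of 2 with allylboronic acid pinacol ester (Pd(dppf)Cl2, K2CO3, dioxane/H2O, 80 °C) gives 1-allyl-3-(benzyloxy)-5-methoxybenzene F6.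
- mCPBA (CH2Cl2, 0 °C) gives racemic 2-[3-(benzyloxy)-5-methoxybenzyl]oxirane F7.
- Hydrolytic kinetic resolution follows, with the (S,S)-configured (salen)Co(III) acetate catalyst and 0.55 equiv of water. This catalyst enantiomer is expected to leave the (S)-epoxide 6 untouched.
- The other enantiomer is hydrolysed to (R)-3-[3-(benzyloxy)-5-methoxyphenyl]propane-1,2-diol F8 and removed by chromatography.
- Epoxide 6 then enters the conditions of step 3 with one equivalent less base.

**Further compounds**
F1 | step 4 | (S)-4-bromo-1-[3-(benzyloxy)-5-methoxyphenyl]butan-2-yl acetate | BrCC[C@H](Cc1cc(OCc2ccccc2)cc(OC)c1)OC(C)=O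
F2 | step 4 | B-nonyl-9-borabicyclo[3.3.1]nonane | CCCCCCCCCB1C2CCCC1CCC2
F3 | step 3 | (R)-1-[3-(benzyloxy)-5-methoxyphenyl]pent-4-en-2-ol | C=CC[C@H](Cc1cc(OCc2ccccc2)cc(OC)c1)O
F4 | step 3 | (R)-1-[3-(benzyloxy)-5-methoxyphenyl]pent-4-en-2-yl acetate | C=CC[C@H](Cc1cc(OCc2ccccc2)cc(OC)c1)OC(C)=O
F5 | step 3 | (R,E)-1-[3-(benzyloxy)-5-methoxyphenyl]tridec-4-en-2-yl acetate | CCCCCCCC/C=C/C[C@H](Cc1cc(OCc2ccccc2)cc(OC)c1)OC(C)=O
F6 | step 2 | 1-allyl-3-(benzyloxy)-5-methoxybenzene | C=CCc1cc(OCc2ccccc2)cc(OC)c1
F7 | step 2 | racemic 2-[3-(benzyloxy)-5-methoxybenzyl]oxirane | C1C(Cc2cc(OCc3ccccc3)cc(OC)c2)O1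
F8 | step 2 | (R)-3-[3-(benzyloxy)-5-methoxyphenyl]propane-1,2-diol | OC[C@@H](Cc1cc(OCc2ccccc2)cc(OC)c1)O
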